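**Strategy**

Everything rests on cutting the C2–C3 bond of the dihydrofuran ring. C3 is a benzylic carbinol carbon and its neighbour C2 is an ether carbon carrying a 1,1-disubstituted (methylene) alkene. This 1,2-pattern is what an oxygen-substituted allylboronate leaves when its O-bearing terminus adds to the ortho formyl group of an aryl ether. A single acid-catalysed allyl transfer therefore closes the five-membered ring, creates C2 and C3 as the trans (2S,3R) pair and installs the methylene with its oxygenated carbon already attached. The precursor is a salicylaldehyde, tiglate in place, whose phenol oxygen is a stereodefined enol ether bearing CH2Bpin trans to oxygen and CH2OTBS.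

Key step: step 10

Remark (descriptor): in boronates 14 and 15 the aryloxy group is trans to CH2B, which crotyl-type usage calls E; because CH2O outranks CH2B the CIP descriptor is Z.
Remark (vinylation): replacing ethoxide by an aryloxide on an alkoxymethylene malonate is an uphill exchange, so the malonate is first converted into its chloromethylene analogue, which the phenoxide substitutes irreversibly.
Remark (isomers): monosilylation of triol 8 also gives the arm isomer of 9 (silyl ether trans to the aryloxy group); it is carried along unseparated, since both isomers ionise in step 9 to the same equilibrating allylpalladium species.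
Assumption (catalyst sense): TRIP acids are taken to expose the same aldehyde face in the ring-closing mode as in intermolecular allylboration of aryl aldehydes ((R)-acid: Re face), so the (S)-acid is specified for 3R; should the sense prove opposite, the (R)-acid would be used.

**Route**

Step 1
Reactants: 1 diethyl ethoxymethylenemalonate
Product: 3 diethyl 2-(chloromethylidene)propanedioate, via potassium enolate of diethyl formylmalonate 2 (not isolated)
Conditions: KOH (1.0 equiv), EtOH, 0 °C; evaporate; (COCl)2 (1.1 equiv), DMF (cat.), CH2Cl2, 0 °C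
Reagents that add atoms: oxalyl chloride, O=C(Cl)C(Cl)=O
Why: Hydroxide adds to the doubly activated β-carbon and expels ethoxide (vinylic addition–elimination) to give the stabilised formylmalonate enolate, which Vilsmeier-type activation with oxalyl chloride converts into the vinylogous acid chloride, the usual fate of an acylmalonate enol.

Step 2
Reactants: 4 5-acetylsalicylaldehyde
Product: 5 1-[3-(diethoxymethyl)-4-hydroxyphenyl]ethan-1-one
Conditions: HC(OEt)3, EtOH, PPTS (cat.), rt to 40 °C; Et3N
Reagents that add atoms: triethyl orthoformate, CCOC(OCC)OCC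
Why: Orthoformate-driven acetalisation is selective for the aldehyde because the aryl methyl ketone, deactivated by the para hydroxyl, should not ketalise under these mild conditions, and the diethyl acetal is chosen because it hydrolyses quickly in the cold later.

Step 3
Reactants: 5 1-[3-(diethoxymethyl)-4-hydroxyphenyl]ethan-1-one; 3 diethyl 2-(chloromethylidene)propanedioate
Product: 6 diethyl 2-{[4-acetyl-2-(diethoxymethyl)phenoxy]methylidene}propanedioate
Conditions: K2CO3 (1.5 equiv), MeCN, 0 °C → rt
Reagents that add atoms: none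
Why: The phenoxide replaces the vinylic chloride by conjugate addition–elimination, which is irreversible because chloride is lost, and acetal and ketone are inert to carbonate.

Step 4
Reactants: 6 diethyl 2-{[4-acetyl-2-(diethoxymethyl)phenoxy]methylidene}propanedioate
Product: 7 diethyl 2-({2-(diethoxymethyl)-4-[(1R)-1-hydroxyethyl]phenoxy}methylidene)propanedioate
Conditions: (S)-Me-CBS (10 mol%), BH3·SMe2 (0.7 equiv), THF, −20 °C; pH 7 buffer
Reagents that add atoms: none
Why: Corey–Bakshi–Shibata reduction, in which the (S)-oxazaborolidine differentiates aryl from methyl and should deliver the (R)-carbinol as with other acetophenones, while the push–pull malonate alkene, the esters and the acetal are not attacked by borane at this temperature.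

Step 5
Reactants: 7 diethyl 2-({2-(diethoxymethyl)-4-[(1R)-1-hydroxyethyl]phenoxy}methylidene)propanedioate
Product: 8 2-({2-(diethoxymethyl)-4-[(1R)-1-hydroxyethyl]phenoxy}methylidene)propane-1,3-diol
Conditions: iBu2AlH (6 equiv), CH2Cl2, −78 → −40 °C; aq. KNaC4H4O6
Reagents that add atoms: none
Why: Diisobutylaluminium hydride reduces both vinylogous carbonate esters in the 1,2-sense to allylic alcohols, the oxygen donor on the β-carbon disfavouring conjugate reduction, and the low temperature keeps the acetal and the carbinol centre untouched.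

Step 6
Reactants: 8 2-({2-(diethoxymethyl)-4-[(1R)-1-hydroxyethyl]phenoxy}methylidene)propane-1,3-diol
Product: 9 (2Z)-2-{[tert-butyl(dimethyl)silyl]oxymethyl}-3-{2-(diethoxymethyl)-4-[(1R)-1-hydroxyethyl]phenoxy}prop-2-en-1-ol
Conditions: TBSCl (1.0 equiv), imidazole, CH2Cl2/DMF, −30 °C
Reagents that add atoms: tert-butyldimethylsilyl chloride, CC(C)(C)[Si](C)(C)Cl
Why: Silylation is much faster at the primary allylic hydroxyls than at the secondary benzylic one, so one equivalent of silyl chloride should give the monoether (bis-ether and unreacted triol being recycled), and the arm isomer formed alongside converges with 9 in step 9.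

Step 7
Reactants: 9 (2Z)-2-{[tert-butyl(dimethyl)silyl]oxymethyl}-3-{2-(diethoxymethyl)-4-[(1R)-1-hydroxyethyl]phenoxy}prop-2-en-1-ol
Product: 10 (2Z)-2-{[tert-butyl(dimethyl)silyl]oxymethyl}-3-{2-(diethoxymethyl)-4-[(1R)-1-hydroxyethyl]phenoxy}prop-2-en-1-yl methyl carbonate
Conditions: ClCO2Me (1.1 equiv), pyridine, CH2Cl2, −40 °C
Reagents that add atoms: methyl chloroformate, COC(=O)Cl
Why: Acylation with a chloroformate at low temperature discriminates the primary allylic hydroxyl from the secondary benzylic one and installs the leaving group needed for allylpalladium formation.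

Step 8
Reactants: 10 (2Z)-2-{[tert-butyl(dimethyl)silyl]oxymethyl}-3-{2-(diethoxymethyl)-4-[(1R)-1-hydroxyethyl]phenoxy}prop-2-en-1-yl methyl carbonate; 11 tiglic acid
Product: 12 (1R)-1-{3-(diethoxymethyl)-4-[((1Z)-2-{[tert-butyl(dimethyl)silyl]oxymethyl}-3-[(methoxycarbonyl)oxy]prop-1-en-1-yl)oxy]phenyl}ethyl (2E)-2-methylbut-2-enoate
Conditions: EDC·HCl, DMAP, CH2Cl2, 0 °C → rt
Reagents that add atoms: none
Why: Steglich esterification acylates the remaining secondary alcohol at oxygen, so the (R)-centre and the E geometry of the tiglate are retained, and placing the ester here means that no acylation is needed once the sensitive enal exists.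

Step 9
Reactants: 12 (1R)-1-{3-(diethoxymethyl)-4-[((1Z)-2-{[tert-butyl(dimethyl)silyl]oxymethyl}-3-[(methoxycarbonyl)oxy]prop-1-en-1-yl)oxy]phenyl}ethyl (2E)-2-methylbut-2-enoate; 13 bis(pinacolato)diboron
Product: 14 (1R)-1-{3-(diethoxymethyl)-4-[((1Z)-2-{[tert-butyl(dimethyl)silyl]oxymethyl}-3-(4,4,5,5-tetramethyl-1,3,2-dioxaborolan-2-yl)prop-1-en-1-yl)oxy]phenyl}ethyl (2E)-2-methylbut-2-enoate
Conditions: Pd2(dba)3 (2.5 mol%), DMSO, 45 °C
Reagents that add atoms: none
Why: Allylic borylation of the Miyaura type, in which zerovalent palladium ionises the carbonate, the released methoxide activates the diboron for transmetalation and reductive elimination places boron on the unsubstituted allyl terminus, while syn–anti equilibration of the allyl complex should put the aryloxy group syn to the 2-substituent and therefore trans to CH2B.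

Step 10
Reactants: 14 (1R)-1-{3-(diethoxymethyl)-4-[((1Z)-2-{[tert-butyl(dimethyl)silyl]oxymethyl}-3-(4,4,5,5-tetramethyl-1,3,2-dioxaborolan-2-yl)prop-1-en-1-yl)oxy]phenyl}ethyl (2E)-2-methylbut-2-enoate
Product: 16 (1R)-1-[(2S,3R)-2-(3-{[tert-butyl(dimethyl)silyl]oxy}prop-1-en-2-yl)-3-hydroxy-2,3-dihydro-1-benzofuran-5-yl]ethyl (2E)-2-methylbut-2-enoate, via free aldehyde boronate 15 (not isolated)
Conditions: SiO2/10% aq. (CO2H)2, CH2Cl2, 0 °C; cold filtration (Na2SO4, NaHCO3), exchange to toluene below −20 °C; (S)-TRIP (10 mol%), 4 Å MS, toluene, −40 °C; aq. NaHCO3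
Reagents that add atoms: water, O
Why: Mild acid hydrolysis frees the aldehyde at 0 °C, where pinacol γ-aryloxyallylboronates should close only slowly, and the chiral phosphoric acid then hydrogen-bonds to a boronate oxygen while the aldehyde oxygen binds boron, so that the aryloxy-bearing γ-carbon attacks the carbonyl carbon through a six-membered Zimmerman–Traxler chair with allylic transposition of the double bond into the methylene position. The closest known reactions are the thermal ring-closing allylboration of γ-(ω-formylalkoxy)allylboronates, which gives trans-2-alkenyl cyclic ether 3-ols, and the TRIP-catalysed allyl- and crotylboration of aryl aldehydes with pinacol boronates. The dihydrofuran ring closes in the 5-exo-trig mode at the carbonyl carbon, the two arene carbons bridging the equatorial aryloxy and equatorial aryl positions of the chair. The configuration of C2 relative to C3 follows from the enol-ether geometry, since an aryloxy group trans to CH2B must sit equatorial and this gives the anti, that is trans-2,3, arrangement, whereas the absolute sense (attack on the Si face of the aldehyde, 3R and hence 2S) is imposed by the (S)-acid because the remote side-chain centre exerts no bias. The step needs γ- rather than α-attack, which the closed transition state enforces, and catalysed rather than uncatalysed closure, which is secured by the cold release of the aldehyde, the low cyclisation temperature and the acceleration that the acid provides.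

Step 11
Reactants: 16 (1R)-1-[(2S,3R)-2-(3-{[tert-butyl(dimethyl)silyl]oxy}prop-1-en-2-yl)-3-hydroxy-2,3-dihydro-1-benzofuran-5-yl]ethyl (2E)-2-methylbut-2-enoate
Product: 17 (1R)-1-[(2S,3R)-3-(acetyloxy)-2-(3-{[tert-butyl(dimethyl)silyl]oxy}prop-1-en-2-yl)-2,3-dihydro-1-benzofuran-5-yl]ethyl (2E)-2-methylbut-2-enoate
Conditions: Ac2O, pyridine, DMAP (cat.), CH2Cl2, 0 °C
Reagents that add atoms: acetic anhydride, CC(=O)OC(C)=O
Why: Base-mediated O-acylation of the secondary benzylic alcohol breaks no bond to C3, so the trans (2S,3R) configuration is kept.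

Step 12
Reactants: 17 (1R)-1-[(2S,3R)-3-(acetyloxy)-2-(3-{[tert-butyl(dimethyl)silyl]oxy}prop-1-en-2-yl)-2,3-dihydro-1-benzofuran-5-yl]ethyl (2E)-2-methylbut-2-enoate
Product: 18 (1R)-1-[(2S,3R)-3-(acetyloxy)-2-(3-hydroxyprop-1-en-2-yl)-2,3-dihydro-1-benzofuran-5-yl]ethyl (2E)-2-methylbut-2-enoate
Conditions: HF·pyridine, pyridine, THF, 0 °C
Reagents that add atoms: none
Why: Buffered fluoride cleaves the single primary silyl ether without the strong acid or base that would ionise the ortho-oxygen-activated benzylic acetate or cleave the two esters.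

Step 13
Reactants: 18 (1R)-1-[(2S,3R)-3-(acetyloxy)-2-(3-hydroxyprop-1-en-2-yl)-2,3-dihydro-1-benzofuran-5-yl]ethyl (2E)-2-methylbut-2-enoate
Product: 19 (1R)-1-[(2S,3R)-3-(acetyloxy)-2-(3-oxoprop-1-en-2-yl)-2,3-dihydro-1-benzofuran-5-yl]ethyl (2E)-2-methylbut-2-enoate
Conditions: MnO2 (activated, 15 equiv), CH2Cl2, rt
Reagents that add atoms: none
Why: Heterogeneous, neutral oxidation with manganese dioxide is selective for the primary allylic alcohol, the only oxidisable hydroxyl left, and should give the enal without elimination or epimerisation at C2 and C3.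

**Compound list**

1 | diethyl ethoxymethylenemalonate | CCOC=C(C(=O)OCC)C(=O)OCC | starting material
2 | potassium enolate of diethyl formylmalonate | [K+].[O-]C=C(C(=O)OCC)C(=O)OCC | intermediate (not isolated)
3 | diethyl 2-(chloromethylidene)propanedioate | ClC=C(C(=O)OCC)C(=O)OCC | intermediate
4 | 5-acetylsalicylaldehyde | CC(=O)c1ccc(O)c(C=O)c1 | starting material
5 | 1-[3-(diethoxymethyl)-4-hydroxyphenyl]ethan-1-one | CCOC(OCC)c1cc(C(C)=O)ccc1O | intermediate
6 | diethyl 2-{[4-acetyl-2-(diethoxymethyl)phenoxy]methylidene}propanedioate | CCOC(=O)C(=COc1ccc(C(C)=O)cc1C(OCC)OCC)C(=O)OCC | intermediate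
7 | diethyl 2-({2-(diethoxymethyl)-4-[(1R)-1-hydroxyethyl]phenoxy}methylidene)propanedioate | CCOC(=O)C(=COc1ccc([C@@H](C)O)cc1C(OCC)OCC)C(=O)OCC | intermediate
8 | 2-({2-(diethoxymethyl)-4-[(1R)-1-hydroxyethyl]phenoxy}methylidene)propane-1,3-diol | OCC(CO)=COc1ccc([C@@H](C)O)cc1C(OCC)OCC | intermediate
9 | (2Z)-2-{[tert-butyl(dimethyl)silyl]oxymethyl}-3-{2-(diethoxymethyl)-4-[(1R)-1-hydroxyethyl]phenoxy}prop-2-en-1-ol | CCOC(OCC)c1cc([C@@H](C)O)ccc1O/C=C(\CO[Si](C)(C)C(C)(C)C)CO | intermediate
10 | (2Z)-2-{[tert-butyl(dimethyl)silyl]oxymethyl}-3-{2-(diethoxymethyl)-4-[(1R)-1-hydroxyethyl]phenoxy}prop-2-en-1-yl methyl carbonate | CCOC(OCC)c1cc([C@@H](C)O)ccc1O/C=C(\CO[Si](C)(C)C(C)(C)C)COC(=O)OC | intermediate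
11 | tiglic acid | C/C=C(\C)C(=O)O | starting material
12 | (1R)-1-{3-(diethoxymethyl)-4-[((1Z)-2-{[tert-butyl(dimethyl)silyl]oxymethyl}-3-[(methoxycarbonyl)oxy]prop-1-en-1-yl)oxy]phenyl}ethyl (2E)-2-methylbut-2-enoate | CCOC(OCC)c1cc([C@@H](C)OC(=O)/C(C)=C/C)ccc1O/C=C(\CO[Si](C)(C)C(C)(C)C)COC(=O)OC | intermediate
13 | bis(pinacolato)diboron | CC1(C)OB(OC1(C)C)B1OC(C)(C)C(C)(C)O1 | starting material
14 | (1R)-1-{3-(diethoxymethyl)-4-[((1Z)-2-{[tert-butyl(dimethyl)silyl]oxymethyl}-3-(4,4,5,5-tetramethyl-1,3,2-dioxaborolan-2-yl)prop-1-en-1-yl)oxy]phenyl}ethyl (2E)-2-methylbut-2-enoate | CCOC(OCC)c1cc([C@@H](C)OC(=O)/C(C)=C/C)ccc1O/C=C(\CO[Si](C)(C)C(C)(C)C)CB1OC(C)(C)C(C)(C)O1 | intermediate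
15 | (1R)-1-{3-formyl-4-[((1Z)-2-{[tert-butyl(dimethyl)silyl]oxymethyl}-3-(4,4,5,5-tetramethyl-1,3,2-dioxaborolan-2-yl)prop-1-en-1-yl)oxy]phenyl}ethyl (2E)-2-methylbut-2-enoate | O=Cc1cc([C@@H](C)OC(=O)/C(C)=C/C)ccc1O/C=C(\CO[Si](C)(C)C(C)(C)C)CB1OC(C)(C)C(C)(C)O1 | intermediate (not isolated; precursor of the key step)
16 | (1R)-1-[(2S,3R)-2-(3-{[tert-butyl(dimethyl)silyl]oxy}prop-1-en-2-yl)-3-hydroxy-2,3-dihydro-1-benzofuran-5-yl]ethyl (2E)-2-methylbut-2-enoate | C=C(CO[Si](C)(C)C(C)(C)C)[C@@H]1Oc2ccc([C@@H](C)OC(=O)/C(C)=C/C)cc2[C@H]1O | intermediate (product of the key step)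
17 | (1R)-1-[(2S,3R)-3-(acetyloxy)-2-(3-{[tert-butyl(dimethyl)silyl]oxy}prop-1-en-2-yl)-2,3-dihydro-1-benzofuran-5-yl]ethyl (2E)-2-methylbut-2-enoate | C=C(CO[Si](C)(C)C(C)(C)C)[C@@H]1Oc2ccc([C@@H](C)OC(=O)/C(C)=C/C)cc2[C@H]1OC(C)=O | intermediate
18 | (1R)-1-[(2S,3R)-3-(acetyloxy)-2-(3-hydroxyprop-1-en-2-yl)-2,3-dihydro-1-benzofuran-5-yl]ethyl (2E)-2-methylbut-2-enoate | C=C(CO)[C@@H]1Oc2ccc([C@@H](C)OC(=O)/C(C)=C/C)cc2[C@H]1OC(C)=O | intermediate
19 | (1R)-1-[(2S,3R)-3-(acetyloxy)-2-(3-oxoprop-1-en-2-yl)-2,3-dihydro-1-benzofuran-5-yl]ethyl (2E)-2-methylbut-2-enoate | C=C(C=O)[C@@H]1Oc2ccc([C@@H](C)OC(=O)/C(C)=C/C)cc2[C@H]1OC(C)=O | target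

**Step count and risks**

Total step count: 13. Longest linear sequence: 12 (steps 2 to 13 from 4, or equally step 1 and steps 3 to 13 from 1).

The three steps most likely to fail:

1. Step 10. What may go wrong: the uncatalysed ring closure competes with the acid-bound pathway while the aldehyde is being released and handled, so the facial sense at C3 is poorly controlled (the trans relationship is not at risk). The fallback sets out from 14. The acetal is hydrolysed as before and aldehyde 15 is left to close without catalyst in toluene at room temperature. This should give both trans ring diastereomers, 16 and (1R)-1-[(2R,3S)-2-(3-{[tert-butyl(dimethyl)silyl]oxy}prop-1-en-2-yl)-3-hydroxy-2,3-dihydro-1-benzofuran-5-yl]ethyl (2E)-2-methylbut-2-enoate F1. The pair is then differentiated at the carbinol by an enzyme instead of at the bond-forming stage: immobilised Candida antarctica lipase B with vinyl acetate in MTBE at 35 °C should acylate only one diastereomer, a known way of resolving cyclic benzylic carbinols. If F1 is the substrate it becomes (1R)-1-[(2R,3S)-3-(acetyloxy)-2-(3-{[tert-butyl(dimethyl)silyl]oxy}prop-1-en-2-yl)-2,3-dihydro-1-benzofuran-5-yl]ethyl (2E)-2-methylbut-2-enoate F2, and unchanged 16 is separated by chromatography. If 16 is the substrate, the enzyme delivers 17 directly. The fallback comes back to the route at 16.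

2. Step 9. What may go wrong: loss of the electron-rich boronate through allyl–allyl coupling or protodeboronation during isolation, and incomplete syn–anti equilibration of the allylpalladium species. The fallback sets out from 12 and inverts the order of unmasking and borylation so that the boronate never has to be isolated. Acetal hydrolysis of 12 (wet SiO2/oxalic acid, to which carbonate and enol ether are indifferent) gives (1R)-1-{3-formyl-4-[((1Z)-2-{[tert-butyl(dimethyl)silyl]oxymethyl}-3-[(methoxycarbonyl)oxy]prop-1-en-1-yl)oxy]phenyl}ethyl (2E)-2-methylbut-2-enoate F3. Treating F3 with 13 and Pd2(dba)3 in DMSO at 50 °C generates boronate 15 in the presence of its own aldehyde, where it closes at once; one-pot allylic borylation with ring-closing allylboration is a known tandem. Minor cis isomers from any misassembled enol-ether geometry are removed by chromatography, and the trans pair is differentiated enzymatically as described for step 10. The fallback comes back to the route at 16.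

3. Step 6. What may go wrong: statistical over-silylation and competing silylation of the secondary hydroxyl leave little monoether. The fallback sets out from 8. The 1,3-diol is first tied up as its six-membered stannylene acetal 2,2-dibutyl-5-({2-(diethoxymethyl)-4-[(1R)-1-hydroxyethyl]phenoxy}methylidene)-1,3,2-dioxastanninane F4 (Bu2SnO, toluene, reflux with removal of water). This template engages only the two primary hydroxyls and, on treatment with TBSCl, transfers exactly one silyl group, giving 9 (with its arm isomer, as before). The fallback comes back to the route at 9.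

Further compounds
F1 | step 10 | (1R)-1-[(2R,3S)-2-(3-{[tert-butyl(dimethyl)silyl]oxy}prop-1-en-2-yl)-3-hydroxy-2,3-dihydro-1-benzofuran-5-yl]ethyl (2E)-2-methylbut-2-enoate | C=C(CO[Si](C)(C)C(C)(C)C)[C@H]1Oc2ccc([C@@H](C)OC(=O)/C(C)=C/C)cc2[C@@H]1O
F2 | step 10 | (1R)-1-[(2R,3S)-3-(acetyloxy)-2-(3-{[tert-butyl(dimethyl)silyl]oxy}prop-1-en-2-yl)-2,3-dihydro-1-benzofuran-5-yl]ethyl (2E)-2-methylbut-2-enoate | C=C(CO[Si](C)(C)C(C)(C)C)[C@H]1Oc2ccc([C@@H](C)OC(=O)/C(C)=C/C)cc2[C@@H]1OC(C)=O
F3 | step 9 | (1R)-1-{3-formyl-4-[((1Z)-2-{[tert-butyl(dimethyl)silyl]oxymethyl}-3-[(methoxycarbonyl)oxy]prop-1-en-1-yl)oxy]phenyl}ethyl (2E)-2-methylbut-2-enoate | O=Cc1cc([C@@H](C)OC(=O)/C(C)=C/C)ccc1O/C=C(\CO[Si](C)(C)C(C)(C)C)COC(=O)OC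
F4 | step 6 | 2,2-dibutyl-5-({2-(diethoxymethyl)-4-[(1R)-1-hydroxyethyl]phenoxy}methylidene)-1,3,2-dioxastanninane | CCCC[Sn]1(CCCC)OCC(=COc2ccc([C@@H](C)O)cc2C(OCC)OCC)CO1
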